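You cannot read the drain of the intermediate off its own curve: in the zeta run it stands at 10.8% after 3.00 h and 11.1% after 6.00 h, while the target climbs. So you read the drain from what passes through.

| setting | zeta | gamma | flask |
|---|---|---|---|
| substrate | 0.060 M | 0.060 M | 0.060 M |
| partner | 2 equiv | 2 equiv | 2.00 equiv |
| protic impurity | 8.4 mM | 13 mM | 6.00 mM |
| free catalyst | 0.16 mol% | 0.16 mol% | 0.16 mol% |
| second catalyst | 0.2 mol% | 0.2 mol% | 0.2 mol% |
| remark | run made earlier | run made earlier |  |
| time |  |  | 10 h |

| run | time / h | target / % | intermediate / % | over-reaction product / % |
|---|---|---|---|---|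
| zeta | 0.500 | 0.1 | 3.6 | 0.1 |
| zeta | 1.50 | 3.2 | 6.8 | 0.9 |
| zeta | 3.00 | 9.5 | 10.8 | 0.2 |
| zeta | 4.00 | 14.5 | 9.9 | 0.6 |
| zeta | 6.00 | 24.5 | 11.1 | 0.4 |
| gamma | 0.500 | 0.3 | 3.5 | 0.1 |
| gamma | 0.833 | 1.2 | 5.2 | 0 |
| gamma | 1.50 | 3.9 | 7.3 | 0.1 |
| gamma | 3.00 | 10.0 | 10.7 | 0 |
| gamma | 6.00 | 23.4 | 11.9 | 0 |

(readings scatter by 0.5 percentage points)

- the target in the flask at 10 h, as a percentage of the substrate charged
- the intermediate in the flask at 10 h, as a percentage of the substrate charged
- the over-reaction product in the flask at 10 h, as a percentage of the substrate charged
- concentration of partner at 10 h, in M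



This is my own reckoning, rung by rung, from the zeta run. The first rung you can read is the drain: target gained per hour between those two readings, over their mean intermediate, gives

k(drain) = 0.457 /h

I suppose the drain is pseudo-first-order in partner, that each target costs one partner and that the impurity costs its own amount. Partner in the zeta run then stood near 0.101 M, which gives, as a reading, the drain constant, the first-order loss of intermediate per unit of c(partner):

g = 4.50 /M/h

The next rung is intake. The three products together at 6.00 h give

k(in) = 0.0744 /h

This is slower than the drain, so the intermediate tracks a plateau: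

c(intermediate) = k(in) · c(substrate) / (g · c(partner))

The over-reaction product comes after these: it reads 0.4% and 0% in the last readings of the zeta and gamma runs, against a scatter of 0.5 percentage points.

For the flask at 10 h, I expect 47.5% substrate left and partner near 0.0892 M, so a plateau of 8.80%.

The forecast is higher than my plateau on the intermediate, at 10.5%, and gives 39% target, 2% over-reaction product and 0.088 M partner. Of the over-reaction product it says “perhaps with a threshold once impurity is consumed”.

The flask gives 40.0% target, 9.92% intermediate, 2.96% over-reaction product and 0.0882 M partner, each inside the forecast's range.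

    partner + second catalyst + intermediate → second catalyst + target (k = 37300 /M²/h)
    substrate + free catalyst → free catalyst + intermediate (k = 784 /M/h)
    2 substrate → homo dimer (k = 0.00194 /M/h)
    free catalyst + target → free catalyst + over-reaction product (k = 160 /M/h)
    partner + protic impurity → quenched reagent (k = 11.6 /M/h)

With the flask's own 0.0882 M partner and 47.0% substrate, g puts the plateau at 8.81% against 9.92%; at 10 h the flask makes intermediate at 0.904 of the rate it uses it. The neighbour with 3.40 equiv of partner holds the same 47.0% substrate but 0.169 M partner, about twice the flask's. There g gives a drain of 0.761 /h and a plateau of 4.60%. That neighbour holds 5.07% intermediate, half the flask's, and 44.3% target.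

Readings and results stem from a simulated flask from invented constants, noise included.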